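Abbreviations used in names: TBS = tert-butyldimethylsilyl, PMB = 4-methoxybenzyl, (R)-TRIP = (R)-3,3'-bis(2,4,6-triisopropylphenyl)-1,1'-binaphthyl-2,2'-diyl hydrogen phosphate. Core numbering: O1, C2, C3, C3a, C4, O5, C6, C7, C7a (2,3-dihydro-4H-furo[3,2-c]pyran-4-one); ring C atoms are primed.

## Structural features

The target is (2R,3S)-2,6-bis(3,4-dihydroxyphenyl)-3-(4-hydroxy-2-oxo-2H-pyran-6-yl)-2,3-dihydro-4H-furo[3,2-c]pyran-4-one. Ring A (dihydrofuran, O1–C2–C3–C3a–C7a) is fused across C3a=C7a to ring B (2-pyranone, C4(=O)–O5–C6–C7); ring D (catechol) sits on C6, ring E (catechol) on C2, and ring C (4-hydroxy-2-pyranone) is joined through C6' to C3. The only stereocentres are the neighbours C2 and C3, with H-2 and H-3 cis, so the two large groups share one face of a five-membered ring, the less stable arrangement. C3–H is the weak point: once C3 bears a carbonyl carbon or ring C it is α (or vinylogously α) to C=O, and O1, a vinylogous carboxylate oxygen, lies β to it, so enolisation or E1cB opening of O1–C2 followed by re-closure would lead to the trans isomer. The C2–O1 bond is benzylic and para to an oxygen of ring E, so a free phenolate can expel O1 as a quinone methide and strong acid can ionise it. The catechols are oxidation-sensitive, both lactones are open to nucleophiles and the 4'-OH is acidic. The real difficulty is therefore to carry the cis C2/C3 pair through the construction of two pyranone rings. The key step uses the fact that ring A with an ester on C3a and a methyl group on C7a is a cyclic β-alkoxycrotonate: C7 is its only acidic position and the ring holds C7 and the ester carbon C4 on the same side of C3a=C7a, so C6 with ring D can be attached at C7 and O5–C4 closed while C2 and C3 stay untouched.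

## Logic of the disconnections

31 to 30. Only the four aryl O–Si bonds are cut. Free catechols and a free 4-hydroxyphenyl group on C2 would not survive amide bases or oxidants, so they stay masked to the end. The gain is that all earlier steps run on a non-acidic, oxidation-stable substrate. The demand is a desilylation that never forms a phenolate.

30 to 28. Ring C is opened at O1'–C2'. In the forward sense the enol oxygen on C6' acylates a ketene carbon that is unmasked from a dioxinone by loss of acetone (through 29). Ring C is thereby reduced to an acetoacetyl unit on a C3 ketone, and its closure needs neither acid nor base. The demand is that C3–H, α to the ketone in 28, survives about 110 °C.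

28 to 26 and 22. The C5'–C6' bond is cut, after returning the ketone of 28 to the alcohol of 27. C2'–C5' come from 22, and C6' is the carbon already on C3. The demand is a Lewis-acid aldol, because C3–H of 26 is α to the formyl group and β to O1, so no base may be present.

26 to 24. No skeletal bond is cut; the formyl carbon is taken back to CH2–O–PMB (through 25). In this form C3–H is not acidic, which the strongly basic ring B step requires. The price is two adjustments after that step, and the PMB group must be removable without acid or base.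

24 to 15 and 20. The two ring B bonds C6–C7 and C4–O5 are cut. This removes ring B and ring D in one operation and leaves a monocyclic ester that already carries both stereocentres. The demand is exclusive deprotonation at C7, acylation at the γ-carbon, and mono-acylation; the intermediate 23 must then lactonise under mild acid.

20 to 16, 2 to 1, 22 to 21. Only O–Si, amide C–N and enol O–Si bonds are cut; these are protection and activation steps on commercial materials.

15 to 12. The enol ether bond O1–C7a and the C3a–C7a bond are traced back. 15 is the methanolysis–recyclisation isomer of 13 (through 14), and 13 is the C-acetyl derivative of 12. The gain is that ring A with its ester and methyl group comes from a plain cis-4,5-disubstituted butyrolactone. The demand is that the acid-catalysed rearrangement breaks only acyl–oxygen bonds, so that the benzylic C–O bond keeps its configuration.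

12 to 8. The lactone carbonyl is taken back to a terminal alkene: 12 from 10 by oxidative lactonisation, 10 from 8 by anti-Markovnikov hydration (through 9). No stereocentre is involved; the demand is chemoselective oxidation of the primary hydroxyl.

8 to 2 and 6. The C2–C3 bond between the two stereocentres is cut. Both centres are then set in one catalytic step from an achiral aldehyde and an achiral allylboronate. The demand is a geometrically pure Z-boronate (syn relationship) and catalyst control of the aldehyde face.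

6 to 3. The CH2–B carbon is removed (6 to 5), the C–B bond is cut (5 to 4) and the ether is cut (4 to 3). The demand is that the Z geometry is created in the hydroboration and not lost in the homologation.

## Other disconnections considered

Alternative 1: ring A closed at O1–C7a by intramolecular SNAr. The cut is the O1–C7a bond. In the forward step the C2 hydroxyl of the anti aldol adduct A1 adds to C7a of a 4-tosyloxy-2-pyranone under Cs2CO3 and expels tosylate (5-exo addition–elimination), giving the ester A2.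
- In favour: ring B and ring D are in place early, C3 is already at the carboxyl oxidation level, and addition–elimination at a 4-sulfonyloxy-2-pyranone is an easy reaction.
- Against: in both A1 and A2 the C3–H is α to an ester and attached to the pyranone while carbonate is present. Retro-aldol of A1, epimerisation of A2, or E1cB opening of the new O1–C2 bond would all lead to the trans series. Aryl silyl ethers are also labile to Cs2CO3, and the anti- and enantioselective aldol that must deliver A1 has no dependable solution.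
- Structure: the alternative is the equal or the better of the chosen plan, because it is more convergent and needs no protecting-group removal or oxidation at the C3 carbon.
- Mechanism: the chosen plan keeps C3 non-acidic in every basic operation, whereas the alternative exposes an acidic C3–H to base in the very step that closes ring A.
- Step economy: the alternative would be shorter if A1 were available, but this gain depends on an aldol that is not secured.

Alternative 2: ring B last by rhodium C–H annulation with a sulfoxonium ylide. The cuts are C7a–C7 and O5–C6. In the forward step the dihydrofuran-3-carboxylic acid A3, which already carries protected ring C, is metalated at C7a–H by [Cp*RhCl2]2 with NaOAc (trivalent rhodium). The aroyl sulfoxonium ylide A4 is inserted as a carbene, and cyclodehydration gives A5.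
- In favour: no strong base and no cryogenic step, ring D enters last from a stable carbene surrogate, and the carboxylate can only direct to the one cis β-C–H. On functional-group tolerance of the ring B step this alternative is the better one.
- Against: ring C must be built before ring B, so C3–H is vinylogously acidic throughout the synthesis of A3 and during a hot, acetate-buffered annulation. A3 is a β-alkoxyacrylic acid with an enol ether C–H, prone to hydrolysis and decarboxylation. The pyranone carbonyl of ring C can compete as a directing group. A cis, enantiopure A3 is no easier to reach than 15.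
- Structure: both plans close ring B with two bonds and no new stereocentre (equal).
- Mechanism: the alternative is milder in the ring B step, but the chosen plan relies on a dienolate acylation of a well-precedented substrate class, while C–H activation of dihydrofuran acids is less typical.
- Step economy: A4 costs about as many steps as 20 (equal), but more steps are carried with a labile C3–H, so the total is not lower.

Alternative 3: gold-catalysed 6-endo closure of ring C at O1'–C6'. The cut is O1'–C6'. In the forward step Ph3PAuNTf2 (monovalent gold) activates the C3-bound alkyne of the tert-butyl 3-oxo-4-ynoate A6, the ester carbonyl oxygen attacks C6' in 6-endo-dig mode and isobutene is lost, giving A7, which is identical with 30.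
- In favour: room temperature and neutral conditions. This is milder than the thermolysis of step 18, and on this point the alternative is the better one. It is also compatible with the chosen ring B construction, since it only replaces the way ring C is made.
- Against: A6 needs a C3–alkyne. Reaching it from 26 requires a base-mediated one-carbon homologation of an epimerisable aldehyde and then an ynone-forming acylation. The C3–H of A6 is propargylic and γ to the ynone, so allene formation is possible, and 5-exo closure can compete.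
- Structure: same penultimate compound (equal).
- Mechanism: the gold closure is gentler than acylketene generation.
- Step economy: the chosen plan reaches 30 from 25 in four steps without base, while the route through A6 would need more steps and at least one basic step at the aldehyde stage.

Key step: step 13

Remarks on the chemistry:
- (R)-TRIP is assumed to direct the boronate to the Re face of aldehyde 2, the sense this catalyst class shows with aryl aldehydes. If the sense were opposite, the mirror-image catalyst would be used and nothing else changes.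
- Compounds 15, 24 and 31 have the same spatial arrangement at C2 and C3 (H-2/H-3 cis). The C3 descriptor is R while C3 bears CH2O (15, 24, 25, 27) and S once it bears a carbonyl carbon or ring C (26, 28–31); this is a change of CIP priority only.

## Route

Step 1
Reactants: 1 3,4-dihydroxybenzaldehyde
Product: 2 3,4-bis(TBSO)benzaldehyde
Conditions: TBSCl (2.4 equiv), imidazole, DMF, rt
Reagents that add atoms: tert-butyldimethylsilyl chloride, CC(C)(C)[Si](C)(C)Cl
Why: Imidazole-promoted silylation of both phenols; aryl silyl ethers tolerate every later step and are removed at the end by fluoride without base.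

Step 2
Reactants: 3 prop-2-yn-1-ol
Product: 4 4-methoxybenzyl prop-2-yn-1-yl ether
Conditions: NaH, THF, 0 °C; PMBCl, n-Bu4NI (cat.), 0 °C → rt
Reagents that add atoms: 4-methoxybenzyl chloride, COc1ccc(CCl)cc1
Why: Williamson ether synthesis; one equivalent of hydride forms the alkoxide and leaves the far less acidic alkyne C–H alone.

Step 3
Reactants: 4 4-methoxybenzyl prop-2-yn-1-yl ether
Product: 5 (Z)-2-[3-(PMBO)prop-1-en-1-yl]-4,4,5,5-tetramethyl-1,3,2-dioxaborolane
Conditions: HBpin (limiting), [Rh(cod)Cl]2 (1.5 mol%), P(iPr)3 (6 mol%), Et3N, cyclohexane, rt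
Reagents that add atoms: pinacolborane, CC1(C)OBOC1(C)C
Why: Rhodium-catalysed formal trans-hydroboration of a terminal alkyne: a rhodium vinylidene is formed, boryl migration and reductive elimination place boron cis to the chain and should give the Z-alkenylboronate.

Step 4
Reactants: 5 (Z)-2-[3-(PMBO)prop-1-en-1-yl]-4,4,5,5-tetramethyl-1,3,2-dioxaborolane
Product: 6 (Z)-2-[4-(PMBO)but-2-en-1-yl]-4,4,5,5-tetramethyl-1,3,2-dioxaborolane
Conditions: BrCH2Cl, n-BuLi, THF, −78 °C → rt
Reagents that add atoms: bromochloromethane, ClCBr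
Why: Matteson homologation: LiCH2Cl made in situ adds to boron and the alkenyl group migrates with loss of chloride, with retention of the Z double bond; allyl pinacol boronates do not isomerise at room temperature.

Step 5
Reactants: 2 3,4-bis(TBSO)benzaldehyde; 6 (Z)-2-[4-(PMBO)but-2-en-1-yl]-4,4,5,5-tetramethyl-1,3,2-dioxaborolane
Product: 8 (1R,2R)-1-[3,4-bis(TBSO)phenyl]-2-[(PMBO)methyl]but-3-en-1-ol, via pinacol borate ester 7 (not isolated)
Conditions: (R)-TRIP (5 mol%), 4 Å MS, PhMe, −30 °C; aqueous work-up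
Reagents that add atoms: none
Why: Chiral phosphoric acid-catalysed allylboration through a closed chair (Zimmerman–Traxler) transition state: the Z geometry places CH2OPMB axial and gives the syn pair, and the catalyst, hydrogen-bonded to a boronate oxygen and the formyl C–H, exposes the Re face of 2 so that both centres are R; hydrolysis of 7 on work-up frees 8.

Step 6
Reactants: 8 (1R,2R)-1-[3,4-bis(TBSO)phenyl]-2-[(PMBO)methyl]but-3-en-1-ol
Product: 10 (1R,2R)-1-[3,4-bis(TBSO)phenyl]-2-[(PMBO)methyl]butane-1,4-diol, via B-alkyl-9-BBN adduct 9 (not isolated)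
Conditions: 9-BBN (2.5 equiv), THF, 0 °C → rt; NaBO3·4H2O, H2O, rt
Reagents that add atoms: sodium perborate tetrahydrate, [Na+].[Na+].O[B-]1(O)OO[B-](O)(O)OO1.O.O.O.O.O.O
Why: Anti-Markovnikov hydroboration of the monosubstituted alkene by a bulky borane, then C–B oxidation with perborate, which is mild enough for aryl silyl ethers; no stereocentre is touched.

Step 7
Reactants: 10 (1R,2R)-1-[3,4-bis(TBSO)phenyl]-2-[(PMBO)methyl]butane-1,4-diol
Product: 12 (4R,5R)-5-[3,4-bis(TBSO)phenyl]-4-[(PMBO)methyl]oxolan-2-one, via lactol 11 (not isolated)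
Conditions: TEMPO (0.2 equiv), PhI(OAc)2 (2.5 equiv), CH2Cl2, rt
Reagents that add atoms: none
Why: Oxoammonium oxidation selects the primary alcohol; the hydroxy aldehyde closes onto the benzylic hydroxyl to lactol 11, which is oxidised to the γ-lactone, and since no C–O bond at a stereocentre is broken the syn adduct becomes the cis lactone.

Step 8
Reactants: 12 (4R,5R)-5-[3,4-bis(TBSO)phenyl]-4-[(PMBO)methyl]oxolan-2-one
Product: 13 (4R,5R)-3-acetyl-5-[3,4-bis(TBSO)phenyl]-4-[(PMBO)methyl]oxolan-2-one (C3 epimers or enol)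
Conditions: LiN(iPr)2 (1.15 equiv), THF, −78 °C; MeC(O)N(OMe)Me (1.5 equiv), −78 → −20 °C; AcOH
Reagents that add atoms: N-methoxy-N-methylacetamide, CC(=O)N(C)OC
Why: Crossed Claisen acylation of the lactone lithium enolate with a Weinreb amide; the chelated adduct prevents O-acylation and double acylation, and the new centre C3 is a β-dicarbonyl carbon that disappears in step 9.

Step 9
Reactants: 13 (4R,5R)-3-acetyl-5-[3,4-bis(TBSO)phenyl]-4-[(PMBO)methyl]oxolan-2-one
Product: 15 methyl (4R,5R)-5-[3,4-bis(TBSO)phenyl]-4-[(PMBO)methyl]-2-methyl-4,5-dihydrofuran-3-carboxylate, via hydroxy keto ester 14 (not isolated)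
Conditions: HCl (1.25 M in MeOH), CH2Cl2, 0 °C → rt
Reagents that add atoms: methanol, CO
Why: α-Acyl lactone (Korte) rearrangement: acid-catalysed methanolysis of the activated lactone gives 14, whose benzylic hydroxyl adds to the acetyl carbonyl and loses water to form the conjugated β-alkoxy acrylate; only acyl–oxygen bonds are broken, so C4 and C5 should stay cis.

Step 10
Reactants: 16 3,4-dihydroxybenzoic acid
Product: 18 3,4-bis(TBSO)benzoic acid, via silyl ester 17 (not isolated)
Conditions: TBSCl (3.5 equiv), imidazole, DMF, rt; then AcOH/THF/H2O (3:1:1), rt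
Reagents that add atoms: tert-butyldimethylsilyl chloride, CC(C)(C)[Si](C)(C)Cl
Why: Exhaustive silylation followed by selective hydrolysis of the much more labile silyl ester; aryl silyl ethers are stable to aqueous acetic acid.

Step 11
Reactants: 18 3,4-bis(TBSO)benzoic acid
Product: 20 3,4-bis(TBSO)-N-methoxy-N-methylbenzamide, via acyl imidazole 19 (not isolated)
Conditions: CDI (1.1 equiv), CH2Cl2, rt; then MeNHOMe·HCl (1.3 equiv), rt
Reagents that add atoms: N,O-dimethylhydroxylamine hydrochloride, CNOC.Cl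
Why: Activation of the acid as the acyl imidazole with loss of CO2, then aminolysis; the neutral to weakly acidic medium spares the silyl ethers.

Step 12
Reactants: 21 2,2,6-trimethyl-4H-1,3-dioxin-4-one
Product: 22 [(2,2-dimethyl-6-methylidene-6H-1,3-dioxin-4-yl)oxy]trimethylsilane
Conditions: LiN(iPr)2, THF, −78 °C; TMSCl, −78 → 0 °C; distillation
Reagents that add atoms: chlorotrimethylsilane, C[Si](C)(C)Cl
Why: γ-Deprotonation of the vinylogous ester and O-silylation of the dienolate give the silyl dienol ether needed for the vinylogous Mukaiyama aldol of step 16.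

Step 13
Reactants: 15 methyl (4R,5R)-5-[3,4-bis(TBSO)phenyl]-4-[(PMBO)methyl]-2-methyl-4,5-dihydrofuran-3-carboxylate; 20 3,4-bis(TBSO)-N-methoxy-N-methylbenzamide
Product: 24 (2R,3R)-2,6-bis[3,4-bis(TBSO)phenyl]-3-[(PMBO)methyl]-2,3-dihydro-4H-furo[3,2-c]pyran-4-one, via keto ester 23 (not isolated)
Conditions: LiN(iPr)2 (1.1 equiv), THF, −78 °C; 20 (1.1 equiv), −78 → −20 °C; AcOH; then camphorsulfonic acid (0.1 equiv), PhMe, 60 °C
Reagents that add atoms: none
Why: LiN(iPr)2 removes a proton from the C7 methyl of 15 to give the ester-conjugated lithium dienolate, whose γ-carbon C7 adds to the carbonyl of 20; the N-methoxy lithium chelate holds the tetrahedral adduct until the acetic acid quench releases aryl ketone 23, so the C6–C7 bond is made once only (a vinylogous Claisen condensation, the closest known type being γ-acylation of β-alkoxycrotonate and 2-methyl-4,5-dihydrofuran-3-carboxylate dienolates on the way to 4-alkoxy-6-aryl-2-pyranones). With catalytic sulfonic acid in warm toluene 23 enolises toward C7, the enol oxygen adds to the ester carbonyl C4 in a 6-exo-trig closure and loss of methanol gives the 2-pyranone ring B (O5–C4). No stereocentre is formed; C2 and C3 are spectators because C3 carries only an ether-protected CH2 group and an anion at C3 would not be conjugated with the ester. The selectivity needed is γ over α acylation and C7 over C3 deprotonation: C3a is fully substituted and shielded by the C3 substituent, and only the C7 protons give an ester-conjugated anion. Ring A fixes the acylated methyl group and the ester cis on C3a=C7a, so lactonisation needs no double-bond isomerisation. The aryl silyl ethers and the PMB ether tolerate amide base at −78 °C and a tenth of an equivalent of sulfonic acid in a non-ionising solvent.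

Step 14
Reactants: 24 (2R,3R)-2,6-bis[3,4-bis(TBSO)phenyl]-3-[(PMBO)methyl]-2,3-dihydro-4H-furo[3,2-c]pyran-4-one
Product: 25 (2R,3R)-2,6-bis[3,4-bis(TBSO)phenyl]-3-(hydroxymethyl)-2,3-dihydro-4H-furo[3,2-c]pyran-4-one
Conditions: DDQ (1.3 equiv), CH2Cl2/pH 7 buffer (18:1), 0 °C
Reagents that add atoms: none
Why: Oxidative PMB cleavage by hydride abstraction from the electron-rich 4-methoxybenzyl C–H and hydrolysis of the oxocarbenium ion; the silyloxyaryl rings are poorer donors, C2–H is deactivated by the vinylogous ester oxygen O1, and neither acid nor base is involved.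

Step 15
Reactants: 25 (2R,3R)-2,6-bis[3,4-bis(TBSO)phenyl]-3-(hydroxymethyl)-2,3-dihydro-4H-furo[3,2-c]pyran-4-one
Product: 26 (2R,3S)-2,6-bis[3,4-bis(TBSO)phenyl]-4-oxo-2,3-dihydro-4H-furo[3,2-c]pyran-3-carbaldehyde
Conditions: Dess–Martin periodinane (1.5 equiv), CH2Cl2, 0 °C → rt; pH 7 buffer/Na2S2O3 work-up; used crude
Reagents that add atoms: none
Why: Dess–Martin oxidation without base; C3–H, now α to the formyl group, is never exposed to base and 26 is used at once without chromatography.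

Step 16
Reactants: 26 (2R,3S)-2,6-bis[3,4-bis(TBSO)phenyl]-4-oxo-2,3-dihydro-4H-furo[3,2-c]pyran-3-carbaldehyde; 22 [(2,2-dimethyl-6-methylidene-6H-1,3-dioxin-4-yl)oxy]trimethylsilane
Product: 27 6-{2-[(2R,3R)-2,6-bis[3,4-bis(TBSO)phenyl]-4-oxo-2,3-dihydro-4H-furo[3,2-c]pyran-3-yl]-2-hydroxyethyl}-2,2-dimethyl-4H-1,3-dioxin-4-one (both carbinol epimers)
Conditions: BF3·OEt2 (1.2 equiv), CH2Cl2, −78 °C; aq. NaHCO3
Reagents that add atoms: none
Why: Vinylogous Mukaiyama aldol: the BF3-activated aldehyde is attacked by the exocyclic methylene (γ-carbon) of 22 at −78 °C without base, so C3 should not epimerise; the carbinol centre forms without control and is removed in step 17.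

Step 17
Reactants: 27 6-{2-[(2R,3R)-2,6-bis[3,4-bis(TBSO)phenyl]-4-oxo-2,3-dihydro-4H-furo[3,2-c]pyran-3-yl]-2-hydroxyethyl}-2,2-dimethyl-4H-1,3-dioxin-4-one
Product: 28 6-{2-[(2R,3S)-2,6-bis[3,4-bis(TBSO)phenyl]-4-oxo-2,3-dihydro-4H-furo[3,2-c]pyran-3-yl]-2-oxoethyl}-2,2-dimethyl-4H-1,3-dioxin-4-one
Conditions: Dess–Martin periodinane (1.3 equiv), CH2Cl2, 0 °C → rt
Reagents that add atoms: none
Why: Dess–Martin oxidation of the secondary alcohol; the resulting ketone enolises toward the doubly activated CH2 group next to the dioxinone and not toward C3.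

Step 18
Reactants: 28 6-{2-[(2R,3S)-2,6-bis[3,4-bis(TBSO)phenyl]-4-oxo-2,3-dihydro-4H-furo[3,2-c]pyran-3-yl]-2-oxoethyl}-2,2-dimethyl-4H-1,3-dioxin-4-one
Product: 30 (2R,3S)-2,6-bis[3,4-bis(TBSO)phenyl]-3-(4-hydroxy-2-oxo-2H-pyran-6-yl)-2,3-dihydro-4H-furo[3,2-c]pyran-4-one, via acylketene 29 (not isolated)
Conditions: PhMe, 110 °C, 30–45 min
Reagents that add atoms: none
Why: Retro-hetero-Diels–Alder loss of acetone from the dioxinone gives acylketene 29, which is captured by the enol oxygen of the C6' ketone and tautomerises to the 4-hydroxy-2-pyranone ring C; the medium is neutral and contains no base.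

Step 19
Reactants: 30 (2R,3S)-2,6-bis[3,4-bis(TBSO)phenyl]-3-(4-hydroxy-2-oxo-2H-pyran-6-yl)-2,3-dihydro-4H-furo[3,2-c]pyran-4-one
Product: 31 (2R,3S)-2,6-bis(3,4-dihydroxyphenyl)-3-(4-hydroxy-2-oxo-2H-pyran-6-yl)-2,3-dihydro-4H-furo[3,2-c]pyran-4-one
Conditions: HF·pyridine, THF/pyridine, 0 °C → rt; work-up and purification at pH 4–6 under argon
Reagents that add atoms: none
Why: Fluoride cleavage of the four aryl silyl ethers in a buffered, weakly acidic medium, so that no phenolate forms that could open O1–C2 through a quinone methide or epimerise C3.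

## Compound list

1 | 3,4-dihydroxybenzaldehyde | O=Cc1ccc(O)c(O)c1 | starting material
2 | 3,4-bis(TBSO)benzaldehyde | O=Cc1ccc(O[Si](C)(C)C(C)(C)C)c(O[Si](C)(C)C(C)(C)C)c1 | intermediate
3 | prop-2-yn-1-ol | C#CCO | starting material
4 | 4-methoxybenzyl prop-2-yn-1-yl ether | COc1ccc(COCC#C)cc1 | intermediate
5 | (Z)-2-[3-(PMBO)prop-1-en-1-yl]-4,4,5,5-tetramethyl-1,3,2-dioxaborolane | COc1ccc(COC/C=C\B2OC(C)(C)C(C)(C)O2)cc1 | intermediate
6 | (Z)-2-[4-(PMBO)but-2-en-1-yl]-4,4,5,5-tetramethyl-1,3,2-dioxaborolane | COc1ccc(COC/C=C\CB2OC(C)(C)C(C)(C)O2)cc1 | intermediate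
7 | 2-{[(1R,2R)-1-[3,4-bis(TBSO)phenyl]-2-[(PMBO)methyl]but-3-en-1-yl]oxy}-4,4,5,5-tetramethyl-1,3,2-dioxaborolane | C=C[C@H](COCc1ccc(OC)cc1)[C@@H](OB1OC(C)(C)C(C)(C)O1)c1ccc(O[Si](C)(C)C(C)(C)C)c(O[Si](C)(C)C(C)(C)C)c1 | intermediate
8 | (1R,2R)-1-[3,4-bis(TBSO)phenyl]-2-[(PMBO)methyl]but-3-en-1-ol | C=C[C@H](COCc1ccc(OC)cc1)[C@@H](O)c1ccc(O[Si](C)(C)C(C)(C)C)c(O[Si](C)(C)C(C)(C)C)c1 | intermediate
9 | (1R,2R)-4-(9-borabicyclo[3.3.1]nonan-9-yl)-1-[3,4-bis(TBSO)phenyl]-2-[(PMBO)methyl]butan-1-ol | C1CCC2CCCC1B2CC[C@H](COCc1ccc(OC)cc1)[C@@H](O)c1ccc(O[Si](C)(C)C(C)(C)C)c(O[Si](C)(C)C(C)(C)C)c1 | intermediate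
10 | (1R,2R)-1-[3,4-bis(TBSO)phenyl]-2-[(PMBO)methyl]butane-1,4-diol | OCC[C@H](COCc1ccc(OC)cc1)[C@@H](O)c1ccc(O[Si](C)(C)C(C)(C)C)c(O[Si](C)(C)C(C)(C)C)c1 | intermediate
11 | (4R,5R)-5-[3,4-bis(TBSO)phenyl]-4-[(PMBO)methyl]oxolan-2-ol (both anomers) | OC1C[C@H](COCc2ccc(OC)cc2)[C@H](c2ccc(O[Si](C)(C)C(C)(C)C)c(O[Si](C)(C)C(C)(C)C)c2)O1 | intermediate
12 | (4R,5R)-5-[3,4-bis(TBSO)phenyl]-4-[(PMBO)methyl]oxolan-2-one | O=C1C[C@H](COCc2ccc(OC)cc2)[C@H](c2ccc(O[Si](C)(C)C(C)(C)C)c(O[Si](C)(C)C(C)(C)C)c2)O1 | intermediate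
13 | (4R,5R)-3-acetyl-5-[3,4-bis(TBSO)phenyl]-4-[(PMBO)methyl]oxolan-2-one (C3 epimers) | O=C1C(C(C)=O)[C@H](COCc2ccc(OC)cc2)[C@H](c2ccc(O[Si](C)(C)C(C)(C)C)c(O[Si](C)(C)C(C)(C)C)c2)O1 | intermediate
14 | methyl (3R,4R)-2-acetyl-4-[3,4-bis(TBSO)phenyl]-4-hydroxy-3-[(PMBO)methyl]butanoate (C2 epimers) | COC(=O)C(C(C)=O)[C@H](COCc1ccc(OC)cc1)[C@@H](O)c1ccc(O[Si](C)(C)C(C)(C)C)c(O[Si](C)(C)C(C)(C)C)c1 | intermediate
15 | methyl (4R,5R)-5-[3,4-bis(TBSO)phenyl]-4-[(PMBO)methyl]-2-methyl-4,5-dihydrofuran-3-carboxylate | COc1ccc(COC[C@H]2C(C(=O)OC)=C(C)O[C@H]2c2ccc(O[Si](C)(C)C(C)(C)C)c(O[Si](C)(C)C(C)(C)C)c2)cc1 | intermediate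
16 | 3,4-dihydroxybenzoic acid | O=C(O)c1ccc(O)c(O)c1 | starting material
17 | tert-butyldimethylsilyl 3,4-bis(TBSO)benzoate | CC(C)(C)[Si](C)(C)OC(=O)c1ccc(O[Si](C)(C)C(C)(C)C)c(O[Si](C)(C)C(C)(C)C)c1 | intermediate
18 | 3,4-bis(TBSO)benzoic acid | O=C(O)c1ccc(O[Si](C)(C)C(C)(C)C)c(O[Si](C)(C)C(C)(C)C)c1 | intermediate
19 | [3,4-bis(TBSO)phenyl](1H-imidazol-1-yl)methanone | O=C(c1ccc(O[Si](C)(C)C(C)(C)C)c(O[Si](C)(C)C(C)(C)C)c1)n1ccnc1 | intermediate
20 | 3,4-bis(TBSO)-N-methoxy-N-methylbenzamide | CON(C)C(=O)c1ccc(O[Si](C)(C)C(C)(C)C)c(O[Si](C)(C)C(C)(C)C)c1 | intermediate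
21 | 2,2,6-trimethyl-4H-1,3-dioxin-4-one | CC1=CC(=O)OC(C)(C)O1 | starting material
22 | [(2,2-dimethyl-6-methylidene-6H-1,3-dioxin-4-yl)oxy]trimethylsilane | C=C1C=C(O[Si](C)(C)C)OC(C)(C)O1 | intermediate
23 | methyl (4R,5R)-5-[3,4-bis(TBSO)phenyl]-2-{2-[3,4-bis(TBSO)phenyl]-2-oxoethyl}-4-[(PMBO)methyl]-4,5-dihydrofuran-3-carboxylate | COc1ccc(COC[C@H]2C(C(=O)OC)=C(CC(=O)c3ccc(O[Si](C)(C)C(C)(C)C)c(O[Si](C)(C)C(C)(C)C)c3)O[C@H]2c2ccc(O[Si](C)(C)C(C)(C)C)c(O[Si](C)(C)C(C)(C)C)c2)cc1 | intermediate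
24 | (2R,3R)-2,6-bis[3,4-bis(TBSO)phenyl]-3-[(PMBO)methyl]-2,3-dihydro-4H-furo[3,2-c]pyran-4-one | COc1ccc(COC[C@H]2c3c(cc(-c4ccc(O[Si](C)(C)C(C)(C)C)c(O[Si](C)(C)C(C)(C)C)c4)oc3=O)O[C@H]2c2ccc(O[Si](C)(C)C(C)(C)C)c(O[Si](C)(C)C(C)(C)C)c2)cc1 | intermediate
25 | (2R,3R)-2,6-bis[3,4-bis(TBSO)phenyl]-3-(hydroxymethyl)-2,3-dihydro-4H-furo[3,2-c]pyran-4-one | OC[C@H]1c2c(cc(-c3ccc(O[Si](C)(C)C(C)(C)C)c(O[Si](C)(C)C(C)(C)C)c3)oc2=O)O[C@H]1c1ccc(O[Si](C)(C)C(C)(C)C)c(O[Si](C)(C)C(C)(C)C)c1 | intermediate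
26 | (2R,3S)-2,6-bis[3,4-bis(TBSO)phenyl]-4-oxo-2,3-dihydro-4H-furo[3,2-c]pyran-3-carbaldehyde | O=C[C@H]1c2c(cc(-c3ccc(O[Si](C)(C)C(C)(C)C)c(O[Si](C)(C)C(C)(C)C)c3)oc2=O)O[C@H]1c1ccc(O[Si](C)(C)C(C)(C)C)c(O[Si](C)(C)C(C)(C)C)c1 | intermediate
27 | 6-{2-[(2R,3R)-2,6-bis[3,4-bis(TBSO)phenyl]-4-oxo-2,3-dihydro-4H-furo[3,2-c]pyran-3-yl]-2-hydroxyethyl}-2,2-dimethyl-4H-1,3-dioxin-4-one (both carbinol epimers) | CC1(C)OC(=O)C=C(CC(O)[C@H]2c3c(cc(-c4ccc(O[Si](C)(C)C(C)(C)C)c(O[Si](C)(C)C(C)(C)C)c4)oc3=O)O[C@H]2c2ccc(O[Si](C)(C)C(C)(C)C)c(O[Si](C)(C)C(C)(C)C)c2)O1 | intermediate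
28 | 6-{2-[(2R,3S)-2,6-bis[3,4-bis(TBSO)phenyl]-4-oxo-2,3-dihydro-4H-furo[3,2-c]pyran-3-yl]-2-oxoethyl}-2,2-dimethyl-4H-1,3-dioxin-4-one | CC1(C)OC(=O)C=C(CC(=O)[C@H]2c3c(cc(-c4ccc(O[Si](C)(C)C(C)(C)C)c(O[Si](C)(C)C(C)(C)C)c4)oc3=O)O[C@H]2c2ccc(O[Si](C)(C)C(C)(C)C)c(O[Si](C)(C)C(C)(C)C)c2)O1 | intermediate
29 | 5-[(2R,3S)-2,6-bis[3,4-bis(TBSO)phenyl]-4-oxo-2,3-dihydro-4H-furo[3,2-c]pyran-3-yl]pent-1-ene-1,3,5-trione | O=C=CC(=O)CC(=O)[C@H]1c2c(cc(-c3ccc(O[Si](C)(C)C(C)(C)C)c(O[Si](C)(C)C(C)(C)C)c3)oc2=O)O[C@H]1c1ccc(O[Si](C)(C)C(C)(C)C)c(O[Si](C)(C)C(C)(C)C)c1 | intermediate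
30 | (2R,3S)-2,6-bis[3,4-bis(TBSO)phenyl]-3-(4-hydroxy-2-oxo-2H-pyran-6-yl)-2,3-dihydro-4H-furo[3,2-c]pyran-4-one | O=c1cc(O)cc([C@H]2c3c(cc(-c4ccc(O[Si](C)(C)C(C)(C)C)c(O[Si](C)(C)C(C)(C)C)c4)oc3=O)O[C@H]2c2ccc(O[Si](C)(C)C(C)(C)C)c(O[Si](C)(C)C(C)(C)C)c2)o1 | intermediate
31 | (2R,3S)-2,6-bis(3,4-dihydroxyphenyl)-3-(4-hydroxy-2-oxo-2H-pyran-6-yl)-2,3-dihydro-4H-furo[3,2-c]pyran-4-one | O=c1cc(O)cc([C@H]2c3c(cc(-c4ccc(O)c(O)c4)oc3=O)O[C@H]2c2ccc(O)c(O)c2)o1 | target

## Step count and least certain steps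

Total: 19 steps. Longest linear sequence: 15 steps (steps 2–9 and 13–19, from 3 to 31).

Step 13 (key step). The addition of the dienolate to the electron-rich, hindered amide 20 may be slow, so that proton exchange and decay of the dienolate compete, and some attack through the α-carbon C3a cannot be excluded. The fallback makes the C6–C7 bond by a reversible vinylogous aldol addition instead of an acylation. The lithium dienolate of 15 (LiN(iPr)2, THF, −78 °C) is added to aldehyde 2 and quenched cold with AcOH. This should give methyl (4R,5R)-5-[3,4-bis(TBSO)phenyl]-2-{2-[3,4-bis(TBSO)phenyl]-2-hydroxyethyl}-4-[(PMBO)methyl]-4,5-dihydrofuran-3-carboxylate F1 as both carbinol epimers; α-aldolates revert, so the γ-adduct should accumulate. Dess–Martin oxidation of F1 gives keto ester 23, and the sulfonic acid treatment of step 13 returns the route to 24.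

Step 5. The facial selectivity or the syn relationship may be eroded. The ether oxygen of 6 can compete for the phosphoric acid, and a slow catalysed addition to the electron-rich aldehyde lets the uncatalysed racemic pathway take part. The fallback is a Lewis-base-catalysed addition of a Z-allyltrichlorosilane whose geometry is inherited from a Z-alkene; it sets out from 2 and returns at 8.
- (Z)-But-2-ene-1,4-diol F2 (purchased) is mono-alkylated (NaH, PMBCl) to (Z)-4-(PMBO)but-2-en-1-ol F3.
- Corey–Kim chlorination (N-chlorosuccinimide, Me2S) gives, without allylic transposition, (Z)-1-chloro-4-(PMBO)but-2-ene F4.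
- HSiCl3, CuCl and iPr2NEt in Et2O displace chloride with retention of the double-bond geometry to give trichloro[(Z)-4-(PMBO)but-2-en-1-yl]silane F5.
- F5 adds to 2 at −78 °C in CH2Cl2 in the presence of a chiral 2,2'-bipyrrolidine-derived bisphosphoramide, the enantiomer being chosen to expose the Re face. The closed hexacoordinate silicon chair converts the Z geometry into the syn adduct, and hydrolytic work-up gives 8.

Step 9. The benzylic C–O bond para to the silyloxy group may ionise in methanolic HCl, with loss of the cis configuration or methanolysis at that carbon, and the PMB or aryl silyl groups may be partly lost. The fallback is an acyclic Claisen route that needs only a weak acid; it sets out from 8 and returns at 15.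
- Silylation of 8 (Et3SiOTf, 2,6-lutidine) gives [(1R,2R)-1-[3,4-bis(TBSO)phenyl]-2-[(PMBO)methyl]but-3-en-1-yl]oxy(triethyl)silane F6.
- Hydroboration–oxidation (9-BBN, then NaBO3·4H2O) gives (3R,4R)-4-[3,4-bis(TBSO)phenyl]-3-[(PMBO)methyl]-4-(triethylsilyloxy)butan-1-ol F7.
- Oxidative esterification ((C5H5NH)2Cr2O7, MeOH, DMF) gives methyl (3R,4R)-4-[3,4-bis(TBSO)phenyl]-3-[(PMBO)methyl]-4-(triethylsilyloxy)butanoate F8.
- Claisen acylation (LiN(iPr)2, then N-methoxy-N-methylacetamide) gives methyl (3R,4R)-2-acetyl-4-[3,4-bis(TBSO)phenyl]-3-[(PMBO)methyl]-4-(triethylsilyloxy)butanoate F9.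
- Pyridinium p-toluenesulfonate in MeOH removes the triethylsilyl group; the liberated 14 cyclodehydrates to 15.

Step 15. The cis relationship may be lost by enolisation of the aldehyde (C3–H is α to the formyl group and attached to the pyranone) or by E1cB opening of O1–C2 during oxidation, work-up or the next step. The fallback keeps C3 at the carboxylic acid level; it sets out from 25, returns at 28 and bypasses 26, 22 and 27.
- Oxidation of 25 with PhI(OAc)2 and catalytic TEMPO in MeCN/H2O passes through 26 only transiently and gives (2R,3S)-2,6-bis[3,4-bis(TBSO)phenyl]-4-oxo-2,3-dihydro-4H-furo[3,2-c]pyran-3-carboxylic acid F10.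
- 1-Chloro-N,N,2-trimethylprop-1-en-1-amine in CH2Cl2 at 0 °C converts it under neutral conditions into (2R,3S)-2,6-bis[3,4-bis(TBSO)phenyl]-4-oxo-2,3-dihydro-4H-furo[3,2-c]pyran-3-carbonyl chloride F11.
- F11 is added to the lithium dienolate of 21 (LiN(SiMe3)2, THF, −78 °C, two equivalents) to give 28.

Step 18. At 110 °C the ketone of 28 may enolise toward C3, or O1–C2 may open and re-close, either of which would erode the cis configuration before the acylketene is captured. The fallback closes ring C at room temperature through a tert-butyl 3,5-dioxo ester; it sets out from 26 and returns at 30.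
- A BF3·OEt2-mediated Mukaiyama aldol of 26 with 1-tert-butoxy-1,3-bis(trimethylsilyloxy)buta-1,3-diene F12 (from tert-butyl acetoacetate by two successive silylations) gives tert-butyl 5-[(2R,3R)-2,6-bis[3,4-bis(TBSO)phenyl]-4-oxo-2,3-dihydro-4H-furo[3,2-c]pyran-3-yl]-5-hydroxy-3-oxopentanoate F13.
- Dess–Martin oxidation gives tert-butyl 5-[(2R,3S)-2,6-bis[3,4-bis(TBSO)phenyl]-4-oxo-2,3-dihydro-4H-furo[3,2-c]pyran-3-yl]-3,5-dioxopentanoate F14.
- (CF3CO)2O/CF3CO2H in CH2Cl2 at 0 °C → rt removes isobutene and lactonises the enol onto the activated carboxyl to give 30.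

## Further compounds

F1 | step 13 | methyl (4R,5R)-5-[3,4-bis(TBSO)phenyl]-2-{2-[3,4-bis(TBSO)phenyl]-2-hydroxyethyl}-4-[(PMBO)methyl]-4,5-dihydrofuran-3-carboxylate | COc1ccc(COC[C@H]2C(C(=O)OC)=C(CC(O)c3ccc(O[Si](C)(C)C(C)(C)C)c(O[Si](C)(C)C(C)(C)C)c3)O[C@H]2c2ccc(O[Si](C)(C)C(C)(C)C)c(O[Si](C)(C)C(C)(C)C)c2)cc1
F2 | step 5 | (Z)-but-2-ene-1,4-diol | OC/C=C\CO
F3 | step 5 | (Z)-4-(PMBO)but-2-en-1-ol | COc1ccc(COC/C=C\CO)cc1
F4 | step 5 | (Z)-1-chloro-4-(PMBO)but-2-ene | COc1ccc(COC/C=C\CCl)cc1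
F5 | step 5 | trichloro[(Z)-4-(PMBO)but-2-en-1-yl]silane | COc1ccc(COC/C=C\C[Si](Cl)(Cl)Cl)cc1
F6 | step 9 | [(1R,2R)-1-[3,4-bis(TBSO)phenyl]-2-[(PMBO)methyl]but-3-en-1-yl]oxy(triethyl)silane | C=C[C@H](COCc1ccc(OC)cc1)[C@@H](O[Si](CC)(CC)CC)c1ccc(O[Si](C)(C)C(C)(C)C)c(O[Si](C)(C)C(C)(C)C)c1
F7 | step 9 | (3R,4R)-4-[3,4-bis(TBSO)phenyl]-3-[(PMBO)methyl]-4-(triethylsilyloxy)butan-1-ol | OCC[C@H](COCc1ccc(OC)cc1)[C@@H](O[Si](CC)(CC)CC)c1ccc(O[Si](C)(C)C(C)(C)C)c(O[Si](C)(C)C(C)(C)C)c1
F8 | step 9 | methyl (3R,4R)-4-[3,4-bis(TBSO)phenyl]-3-[(PMBO)methyl]-4-(triethylsilyloxy)butanoate | COC(=O)C[C@H](COCc1ccc(OC)cc1)[C@@H](O[Si](CC)(CC)CC)c1ccc(O[Si](C)(C)C(C)(C)C)c(O[Si](C)(C)C(C)(C)C)c1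
F9 | step 9 | methyl (3R,4R)-2-acetyl-4-[3,4-bis(TBSO)phenyl]-3-[(PMBO)methyl]-4-(triethylsilyloxy)butanoate | COC(=O)C(C(C)=O)[C@H](COCc1ccc(OC)cc1)[C@@H](O[Si](CC)(CC)CC)c1ccc(O[Si](C)(C)C(C)(C)C)c(O[Si](C)(C)C(C)(C)C)c1
F10 | step 15 | (2R,3S)-2,6-bis[3,4-bis(TBSO)phenyl]-4-oxo-2,3-dihydro-4H-furo[3,2-c]pyran-3-carboxylic acid | O=C(O)[C@H]1c2c(cc(-c3ccc(O[Si](C)(C)C(C)(C)C)c(O[Si](C)(C)C(C)(C)C)c3)oc2=O)O[C@H]1c1ccc(O[Si](C)(C)C(C)(C)C)c(O[Si](C)(C)C(C)(C)C)c1
F11 | step 15 | (2R,3S)-2,6-bis[3,4-bis(TBSO)phenyl]-4-oxo-2,3-dihydro-4H-furo[3,2-c]pyran-3-carbonyl chloride | O=C(Cl)[C@H]1c2c(cc(-c3ccc(O[Si](C)(C)C(C)(C)C)c(O[Si](C)(C)C(C)(C)C)c3)oc2=O)O[C@H]1c1ccc(O[Si](C)(C)C(C)(C)C)c(O[Si](C)(C)C(C)(C)C)c1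
F12 | step 18 | 1-tert-butoxy-1,3-bis(trimethylsilyloxy)buta-1,3-diene | C=C(O[Si](C)(C)C)C=C(OC(C)(C)C)O[Si](C)(C)C
F13 | step 18 | tert-butyl 5-[(2R,3R)-2,6-bis[3,4-bis(TBSO)phenyl]-4-oxo-2,3-dihydro-4H-furo[3,2-c]pyran-3-yl]-5-hydroxy-3-oxopentanoate | CC(C)(C)OC(=O)CC(=O)CC(O)[C@H]1c2c(cc(-c3ccc(O[Si](C)(C)C(C)(C)C)c(O[Si](C)(C)C(C)(C)C)c3)oc2=O)O[C@H]1c1ccc(O[Si](C)(C)C(C)(C)C)c(O[Si](C)(C)C(C)(C)C)c1
F14 | step 18 | tert-butyl 5-[(2R,3S)-2,6-bis[3,4-bis(TBSO)phenyl]-4-oxo-2,3-dihydro-4H-furo[3,2-c]pyran-3-yl]-3,5-dioxopentanoate | CC(C)(C)OC(=O)CC(=O)CC(=O)[C@H]1c2c(cc(-c3ccc(O[Si](C)(C)C(C)(C)C)c(O[Si](C)(C)C(C)(C)C)c3)oc2=O)O[C@H]1c1ccc(O[Si](C)(C)C(C)(C)C)c(O[Si](C)(C)C(C)(C)C)c1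
A1 | alternative 1 | methyl (2S,3R)-3-[3,4-bis(TBSO)phenyl]-2-{6-[3,4-bis(TBSO)phenyl]-2-oxo-4-(tosyloxy)-2H-pyran-3-yl}-3-hydroxypropanoate | COC(=O)[C@@H](c1c(OS(=O)(=O)c2ccc(C)cc2)cc(-c2ccc(O[Si](C)(C)C(C)(C)C)c(O[Si](C)(C)C(C)(C)C)c2)oc1=O)[C@@H](O)c1ccc(O[Si](C)(C)C(C)(C)C)c(O[Si](C)(C)C(C)(C)C)c1
A2 | alternative 1 | methyl (2R,3S)-2,6-bis[3,4-bis(TBSO)phenyl]-4-oxo-2,3-dihydro-4H-furo[3,2-c]pyran-3-carboxylate | COC(=O)[C@H]1c2c(cc(-c3ccc(O[Si](C)(C)C(C)(C)C)c(O[Si](C)(C)C(C)(C)C)c3)oc2=O)O[C@H]1c1ccc(O[Si](C)(C)C(C)(C)C)c(O[Si](C)(C)C(C)(C)C)c1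
A3 | alternative 2 | (4S,5R)-5-[3,4-bis(TBSO)phenyl]-4-{2-oxo-4-[2-(trimethylsilyl)ethoxy]-2H-pyran-6-yl}-4,5-dihydrofuran-3-carboxylic acid | O=c1cc(OCC[Si](C)(C)C)cc([C@H]2C(C(=O)O)=CO[C@H]2c2ccc(O[Si](C)(C)C(C)(C)C)c(O[Si](C)(C)C(C)(C)C)c2)o1
A4 | alternative 2 | dimethylsulfoxonium 2-[3,4-bis(TBSO)phenyl]-2-oxoethylide | CS(C)(=O)=CC(=O)c1ccc(O[Si](C)(C)C(C)(C)C)c(O[Si](C)(C)C(C)(C)C)c1
A5 | alternative 2 | (2R,3S)-2,6-bis[3,4-bis(TBSO)phenyl]-3-{2-oxo-4-[2-(trimethylsilyl)ethoxy]-2H-pyran-6-yl}-2,3-dihydro-4H-furo[3,2-c]pyran-4-one | O=c1cc(OCC[Si](C)(C)C)cc([C@H]2c3c(cc(-c4ccc(O[Si](C)(C)C(C)(C)C)c(O[Si](C)(C)C(C)(C)C)c4)oc3=O)O[C@H]2c2ccc(O[Si](C)(C)C(C)(C)C)c(O[Si](C)(C)C(C)(C)C)c2)o1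
A6 | alternative 3 | tert-butyl 5-[(2R,3S)-2,6-bis[3,4-bis(TBSO)phenyl]-4-oxo-2,3-dihydro-4H-furo[3,2-c]pyran-3-yl]-3-oxopent-4-ynoate | CC(C)(C)OC(=O)CC(=O)C#C[C@H]1c2c(cc(-c3ccc(O[Si](C)(C)C(C)(C)C)c(O[Si](C)(C)C(C)(C)C)c3)oc2=O)O[C@H]1c1ccc(O[Si](C)(C)C(C)(C)C)c(O[Si](C)(C)C(C)(C)C)c1
A7 | alternative 3 | (2R,3S)-2,6-bis[3,4-bis(TBSO)phenyl]-3-(4-hydroxy-2-oxo-2H-pyran-6-yl)-2,3-dihydro-4H-furo[3,2-c]pyran-4-one | O=c1cc(O)cc([C@H]2c3c(cc(-c4ccc(O[Si](C)(C)C(C)(C)C)c(O[Si](C)(C)C(C)(C)C)c4)oc3=O)O[C@H]2c2ccc(O[Si](C)(C)C(C)(C)C)c(O[Si](C)(C)C(C)(C)C)c2)o1
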